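## Analysis of the target

Prinsepiol is a furofuran lignan: a cis-fused 3,7-dioxabicyclo[3.3.0]octane with hydroxyl groups on both bridgeheads (C1, C5), 4-hydroxy-3-methoxyphenyl groups on C2 and C6, ring oxygens O3 and O7, and methylene groups C4 and C8; this numbering is kept for all intermediates, open-chain ones included. A C2 axis through the midpoint of C1–C5 pairs the four stereocenters: C1 and C5 are S, C2 and C6 are R, and each aryl group lies on the convex face, cis to the hydroxyl on the neighbouring bridgehead. C1 and C5 are adjacent, fully substituted, oxygen-bearing carbons, and making this di-tertiary cis-diol with absolute control is the main difficulty, because no hydrogen is left there for later correction. The second difficulty is to place C2 and C6 correctly relative to bridgeheads that carry no hydrogen. The sensitive groups are the free guaiacyl phenols (easily oxidised), the benzylic ether bonds C2–O3 and C6–O7 para to those phenols (acid-labile, prone to epimerisation or reductive opening), and the 1,2-diol. The strategy rests on one feature: C2 and C6 are benzylic carbons para to a free phenol, and each is 1,4-related, across the C1–C5 bond, to a carbon (C4 or C8) on the other carbinol carbon. If C4 and C8 are raised to the carboxyl level, the bonds C2–O3 and C6–O7 become additions of a carboxylic acid to a p-quinone methide that can be generated from a benzylic C–H bond, and the open-chain compound behind them is a C2-symmetric 2,3-dibenzylated tartaric acid.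

## Retrosynthetic reasoning

**16 to 14 by way of 15.** No skeletal bond is cut here; only the oxidation level of C4 and C8 changes. 16 is traced to the bis-lactol 15 and then to the bis-lactone 14. The carbonyl groups are wanted because a carboxyl-level carbon is what can close the rings at C2 and C6. Forward, two γ-lactones must be taken to cyclic ethers in two stages (hydride reduction to the lactol, then ionic deoxygenation) without ionising C2–O3 and C6–O7.

**14 to 10.** The bonds C2–O3 and C6–O7 are cut. They are chosen because each is a benzylic C–O bond para to a free phenol, so each can be formed by conjugate addition of a carboxylic acid to a p-quinone methide, first 11 and then 13, by way of the monolactone 12. Cutting the acyl bonds C4–O3 and C8–O7 instead would require benzylic alcohols at C2 and C6, which means two more stereocenters to carry and set. Cutting C1–C5 would give up absolute control of the carbinol carbons. The gain is that the diacid 10 has only two stereocenters and full C2 symmetry, while both rings and both benzylic stereocenters arise in one operation from C–H bonds. Forward, the reaction must dehydrogenate twice at benzylic carbon, close two five-membered rings, and put each aryl group on the face of the hydroxyls. Only the (S,S) threo arrangement of 10 allows the second closure, because it leads to a cis-fused bicycle.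

**10 to 7 by way of 9 and 8.** These are unmasking steps only. The phenols are carried as benzyl ethers, the acids as methyl esters and the diol as an isopropylidene ketal, removed in the order ketal, esters, benzyl ethers. Hydrogenolysis comes last so that the very polar 10 is obtained by filtration and is the only compound that meets the oxidant with free phenols.

**7 to 5 and 2, then 5 to 3 and 2.** The bonds C5–C6 and C1–C2, between each carbinol carbon and its benzylic carbon, are cut. This is the place to cut because both quaternary carbinols are then made from 3, the acetonide of dimethyl D-tartrate, whose C2 symmetry, threo relationship and (S,S) configuration are those required in 10. Forward, two successive ester enolate alkylations, by way of the enolates 4 and 6, with the benzylic bromide 2 must each occur with retention at the carbinol carbon.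

**2 to 1.** The bromide is made from the commercial benzyl-protected vanillyl alcohol 1 by functional group exchange.

## Alternatives that were turned down

**Alternative 1:** The bonds C1–C8 and C5–C4 are cut. The C2-symmetric diketone acetonide A1, which belongs to the natural (R,R) chiral-pool series, would be deprotonated twice in one flask with a strong amide base and hydroxymethylated with benzyl chloromethyl ether A3 to give the bis(benzyloxymethyl) diketone A2. No ring closes in this step. In its favour, C4 and C8 arrive at the ether oxidation level, so no lactone has to be reduced later; the cheaper natural chiral-pool series is used; and the phenols stay silylated until the end. On these points it is stronger than the chosen route. Against it, the enolate of an aryl ketone on a dioxolane carbon is fully substituted and has a ring oxygen in the β-position, and the hard chloromethyl ether invites O-alkylation; two quaternary centers must be made in one flask with the trans arrangement kept; and the key step sets neither C2 nor C6. Those centers would then depend on reagent-controlled reduction of two hindered aryl ketones next to quaternary carbons, followed by debenzylation and two etherifications. The chosen route alkylates softer ester enolates with a reactive benzylic bromide and sets C2 and C6 in the ring closure itself, where the bridgehead hydroxyls bias the face.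

**Alternative 2:** The C5–C6 bond is cut. Irradiation of the monocyclic oxolan-3-one A4 would excite the C5 ketone, which abstracts a benzylic hydrogen from the arylmethyl ether; the 1,5-biradical closes the second oxolane and creates the C5 hydroxyl, giving the bis(silyl) ether A5 of 16 (Norrish–Yang cyclisation). In its favour, the step makes a C–C bond, a ring and the tertiary alcohol at the final oxidation level, and only a desilylation remains; here it is clearly stronger than the chosen route, which needs two reductions after its key step. Against it, A4 is an unsymmetrical, enantiopure compound with a quaternary carbinol next to an aryl-bearing stereocenter, and reaching it is a linear synthesis that ignores the C2 symmetry of the target. The ketone also has oxygen on both α-carbons, so α-cleavage competes with hydrogen abstraction, and the biradical can revert or fragment. The configuration at C6 depends on the collapse of a long-lived biradical. The chosen route uses the symmetry (two identical closures), takes both carbinol centers from one chiral-pool compound, and runs in the ground state.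

**Alternative 3:** The C1–C5 bond is cut together with C2–O3 and C6–O7. One-electron oxidation of ferulic acid A6 with iron trichloride (FeCl3) under dioxygen, or with a laccase, couples two phenoxyl radicals at their β-carbons, and each carboxylic acid adds to the quinone methide of the other half to give the bis-lactone A7. In its favour, a single step from the cheap acid A6 builds the whole skeleton with the correct relative configuration at C2 and C6; in step count to the bicycle it is stronger than anything else considered, and its ring closure is the same acid-to-quinone-methide addition used in the chosen route. Against it, β–β coupling competes with other coupling modes, A7 is formed as a racemate, and A7 has hydrogen at C1 and C5 where the target has hydroxyl. Hydroxylating the bridgeheads would require enolates at C1 and C5, and each has the acyloxy oxygen of the other lactone on its β-carbon, so ring-opening elimination is the expected result. The chosen route keeps the same lactonisation but brings both tertiary hydroxyls and the absolute configuration in from the start.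

Key step: step 7

Remark (assumption): the lithium enolates 4 and 6 are taken to react with the benzylic bromide on the face cis to the vicinal ester (net retention at the carbinol carbon), the course known for alkylation of enolate 4. The configuration of 7 follows from this and is to be verified on 5.

## Route

Step 1
Reactants: 1 4-benzyloxy-3-methoxybenzyl alcohol
Product: 2 4-benzyloxy-3-methoxybenzyl bromide
Conditions: PBr3 (0.4 equiv), Et2O, 0 °C
Reagents that add atoms: phosphorus tribromide, BrP(Br)Br
Why: Bromodehydroxylation of a primary benzylic alcohol through its phosphite ester (SN2 by bromide); the aryl benzyl and methyl ethers are inert, and the bromide is used freshly.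

Step 2
Reactants: 3 dimethyl (4S,5S)-2,2-dimethyl-1,3-dioxolane-4,5-dicarboxylate; 2 4-benzyloxy-3-methoxybenzyl bromide
Product: 5 dimethyl (4S,5S)-4-[(4-benzyloxy-3-methoxyphenyl)methyl]-2,2-dimethyl-1,3-dioxolane-4,5-dicarboxylate, via lithium enolate 4 (not isolated)
Conditions: LiN(iPr)2 (LDA, 1.1 equiv), THF–HMPA, −78 °C; then 2, −78 → −50 °C
Reagents that add atoms: none
Why: Alkylation of a lithium ester enolate; the exocyclic enolate 4 resists β-elimination at −78 °C because the ring C–O bond lies near the enolate plane, and it is trapped by the reactive benzylic bromide. The new C1–C2 bond is expected on the face cis to the vicinal ester, which keeps the trans-diester arrangement (retention, 4S,5S). 5 is purified to one diastereomer, because its epimer at the quaternary carbon would lead into the enantiomeric series after the next enolisation.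

Step 3
Reactants: 5 dimethyl (4S,5S)-4-[(4-benzyloxy-3-methoxyphenyl)methyl]-2,2-dimethyl-1,3-dioxolane-4,5-dicarboxylate; 2 4-benzyloxy-3-methoxybenzyl bromide
Product: 7 dimethyl (4S,5S)-4,5-bis[(4-benzyloxy-3-methoxyphenyl)methyl]-2,2-dimethyl-1,3-dioxolane-4,5-dicarboxylate, via lithium enolate 6 (not isolated)
Conditions: LiN(iPr)2 (LDA, 1.2 equiv), THF–HMPA, −78 °C; then 2, −78 → −40 °C
Reagents that add atoms: none
Why: Second lithium ester enolate alkylation; in 6 the only stereocenter is the quaternary carbon C1, and the bromide should add to C5 anti to the C1 arylmethyl group and cis to the C1 ester, the same sense as in step 2, giving the C2-symmetric trans-diester. The meso diester that the other face would give is a separable diastereomer.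

Step 4
Reactants: 7 dimethyl (4S,5S)-4,5-bis[(4-benzyloxy-3-methoxyphenyl)methyl]-2,2-dimethyl-1,3-dioxolane-4,5-dicarboxylate
Product: 8 dimethyl (2S,3S)-2,3-bis[(4-benzyloxy-3-methoxyphenyl)methyl]-2,3-dihydroxybutanedioate
Conditions: 2 M HCl, MeOH–H2O, 60 °C
Reagents that add atoms: none
Why: Acid hydrolysis of the isopropylidene ketal; cleavage occurs at the ketal carbon, and no cation can form at the carbinol carbons (each is α to an ester), so the configuration is untouched. Benzyl aryl ethers and methyl esters survive.

Step 5
Reactants: 8 dimethyl (2S,3S)-2,3-bis[(4-benzyloxy-3-methoxyphenyl)methyl]-2,3-dihydroxybutanedioate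
Product: 9 (2S,3S)-2,3-bis[(4-benzyloxy-3-methoxyphenyl)methyl]-2,3-dihydroxybutanedioic acid
Conditions: LiOH (6 equiv), THF–MeOH–H2O, 40 °C; then 1 M HCl to pH 2
Reagents that add atoms: lithium hydroxide, [Li+].[OH-]
Why: Saponification (BAc2) of two α-hydroxy esters, helped by the neighbouring hydroxyl; the carbinol carbons have no α-hydrogen and cannot epimerise, and carboxylate formation disfavours retro-aldol cleavage of C1–C5.

Step 6
Reactants: 9 (2S,3S)-2,3-bis[(4-benzyloxy-3-methoxyphenyl)methyl]-2,3-dihydroxybutanedioic acid
Product: 10 (2S,3S)-2,3-dihydroxy-2,3-bis(4-hydroxy-3-methoxybenzyl)butanedioic acid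
Conditions: H2 (1 atm), 10% Pd/C, MeOH–EtOAc, rt
Reagents that add atoms: none
Why: Hydrogenolysis of two aryl benzyl ethers; the C1–C2 and C5–C6 bonds are benzylic C–C bonds and are not cleaved. Filtration and evaporation give the polar diacid without aqueous work-up.

Step 7
Reactants: 10 (2S,3S)-2,3-dihydroxy-2,3-bis(4-hydroxy-3-methoxybenzyl)butanedioic acid
Product: 14 (1S,2R,5S,6R)-1,5-dihydroxy-2,6-bis(4-hydroxy-3-methoxyphenyl)-3,7-dioxabicyclo[3.3.0]octane-4,8-dione, via quinone methide diacid 11 (not isolated), via monolactone acid 12 (not isolated), via quinone methide monolactone 13 (not isolated)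
Conditions: DDQ (2.1 equiv), dry 1,4-dioxane, 4 Å MS, 10 °C → rt
Reagents that add atoms: none
Why: DDQ forms a charge-transfer complex with the electron-rich phenol and takes a hydride equivalent from the para benzylic carbon C2, giving the p-quinone methide 11 and the hydroquinone; 11 cannot tautomerise to a styrene because C1 carries no hydrogen. The C4 carboxylic acid on the neighbouring carbinol C5 then adds to the methide carbon in a 5-exo-trig 1,6-conjugate addition that restores the arene and closes the first γ-lactone (ring A, C2–O3) in 12; a second dehydrogenation at C6 gives 13, and the C8 acid closes ring B (C6–O7) in the same 5-exo-trig mode. The closest known reaction type is the DDQ oxidation of 4-alkylphenols to quinone methides with intramolecular capture by oxygen nucleophiles, including oxidative γ-lactonisation of 4-arylbutanoic acids. Regioselectivity follows from ring size: the carboxyl on the same carbinol carbon could only give a β-lactone and the tertiary hydroxyls only an oxirane or oxetane, so the 1,4-related acid is the one nucleophile that can close a five-membered ring. C2 is set in the first closure, where the planar methide is attacked so that the aryl group ends on the face of ring A that carries the two small hydroxyls at C1 and C5, not the face crowded by the C8 carboxyl and the C6 arylmethyl group. C6 is set in the second closure, where the (1S,5S) configuration allows only a cis ring fusion and the aryl group takes the convex face, again cis to the bridgehead hydroxyls. Chemoselectivity for benzylic dehydrogenation over ipso attack on the phenol ring is characteristic of the quinone oxidant, and the acyloxy group now on C2 and C6 makes the remaining benzylic hydrogen less hydridic, so 2.1 equivalents should stop at 14. Dry dioxane is used so that water does not intercept 11 and 13.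

Step 8
Reactants: 14 (1S,2R,5S,6R)-1,5-dihydroxy-2,6-bis(4-hydroxy-3-methoxyphenyl)-3,7-dioxabicyclo[3.3.0]octane-4,8-dione
Product: 15 (1S,2R,5S,6R)-2,6-bis(4-hydroxy-3-methoxyphenyl)-3,7-dioxabicyclo[3.3.0]octane-1,4,5,8-tetrol (mixture of anomers at C4 and C8)
Conditions: iBu2AlH (DIBAL-H, 7 equiv), THF–CH2Cl2, −78 °C; then aq. potassium sodium tartrate
Reagents that add atoms: none
Why: Partial reduction of γ-lactones to lactols with DIBAL-H; four equivalents are consumed by the two phenols and the two tertiary hydroxyls, and the tetrahedral aluminium hemiacetals, held by the adjacent alkoxide, should not collapse before work-up. No stereocenter of the target is affected.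

Step 9
Reactants: 15 (1S,2R,5S,6R)-2,6-bis(4-hydroxy-3-methoxyphenyl)-3,7-dioxabicyclo[3.3.0]octane-1,4,5,8-tetrol
Product: 16 prinsepiol, (1S,2R,5S,6R)-2,6-bis(4-hydroxy-3-methoxyphenyl)-3,7-dioxabicyclo[3.3.0]octane-1,5-diol
Conditions: Et3SiH (6 equiv), BF3·OEt2 (4 equiv), CH2Cl2–MeCN, −78 → −30 °C
Reagents that add atoms: none
Why: Ionic hydrogenation of lactols: the Lewis acid ionises each anomeric hydroxyl to a ring oxocarbenium ion, which the silane reduces to CH2, so C4 and C8 end as non-stereogenic methylenes. The low temperature is chosen so that the lactols ionise much faster than the benzylic bonds C2–O3 and C6–O7.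

## Compound list

1 | 4-benzyloxy-3-methoxybenzyl alcohol | COc1cc(CO)ccc1OCc1ccccc1 | starting material
2 | 4-benzyloxy-3-methoxybenzyl bromide | COc1cc(CBr)ccc1OCc1ccccc1 | intermediate
3 | dimethyl (4S,5S)-2,2-dimethyl-1,3-dioxolane-4,5-dicarboxylate (acetonide of dimethyl D-tartrate) | COC(=O)[C@H]1OC(C)(C)O[C@@H]1C(=O)OC | starting material
4 | lithium enolate of 3, methyl (5S)-4-[lithiooxy(methoxy)methylidene]-2,2-dimethyl-1,3-dioxolane-5-carboxylate | [Li]OC(OC)=C1OC(C)(C)O[C@@H]1C(=O)OC | intermediate (not isolated)
5 | dimethyl (4S,5S)-4-[(4-benzyloxy-3-methoxyphenyl)methyl]-2,2-dimethyl-1,3-dioxolane-4,5-dicarboxylate | COC(=O)[C@@]1(Cc2ccc(OCc3ccccc3)c(OC)c2)OC(C)(C)O[C@@H]1C(=O)OC | intermediate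
6 | lithium enolate of 5, methyl (4S)-4-[(4-benzyloxy-3-methoxyphenyl)methyl]-5-[lithiooxy(methoxy)methylidene]-2,2-dimethyl-1,3-dioxolane-4-carboxylate | COC(=O)[C@@]1(Cc2ccc(OCc3ccccc3)c(OC)c2)OC(C)(C)OC1=C(OC)O[Li] | intermediate (not isolated)
7 | dimethyl (4S,5S)-4,5-bis[(4-benzyloxy-3-methoxyphenyl)methyl]-2,2-dimethyl-1,3-dioxolane-4,5-dicarboxylate | COC(=O)[C@@]1(Cc2ccc(OCc3ccccc3)c(OC)c2)OC(C)(C)O[C@]1(Cc2ccc(OCc3ccccc3)c(OC)c2)C(=O)OC | intermediate
8 | dimethyl (2S,3S)-2,3-bis[(4-benzyloxy-3-methoxyphenyl)methyl]-2,3-dihydroxybutanedioate | COC(=O)[C@](O)(Cc1ccc(OCc2ccccc2)c(OC)c1)[C@@](O)(Cc1ccc(OCc2ccccc2)c(OC)c1)C(=O)OC | intermediate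
9 | (2S,3S)-2,3-bis[(4-benzyloxy-3-methoxyphenyl)methyl]-2,3-dihydroxybutanedioic acid | OC(=O)[C@](O)(Cc1ccc(OCc2ccccc2)c(OC)c1)[C@@](O)(Cc1ccc(OCc2ccccc2)c(OC)c1)C(=O)O | intermediate
10 | (2S,3S)-2,3-dihydroxy-2,3-bis(4-hydroxy-3-methoxybenzyl)butanedioic acid | OC(=O)[C@](O)(Cc1ccc(O)c(OC)c1)[C@@](O)(Cc1ccc(O)c(OC)c1)C(=O)O | intermediate
11 | (2S,3S)-2,3-dihydroxy-2-(4-hydroxy-3-methoxybenzyl)-3-[(3-methoxy-4-oxocyclohexa-2,5-dien-1-ylidene)methyl]butanedioic acid | OC(=O)[C@](O)(C=C1C=CC(=O)C(OC)=C1)[C@@](O)(Cc1ccc(O)c(OC)c1)C(=O)O | intermediate (not isolated)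
12 | (2R,3S,4S)-3,4-dihydroxy-4-(4-hydroxy-3-methoxybenzyl)-2-(4-hydroxy-3-methoxyphenyl)-5-oxooxolane-3-carboxylic acid | COc1cc([C@H]2OC(=O)[C@](O)(Cc3ccc(O)c(OC)c3)[C@]2(O)C(=O)O)ccc1O | intermediate (not isolated)
13 | (2R,3S,4S)-3,4-dihydroxy-2-(4-hydroxy-3-methoxyphenyl)-4-[(3-methoxy-4-oxocyclohexa-2,5-dien-1-ylidene)methyl]-5-oxooxolane-3-carboxylic acid | COc1cc([C@H]2OC(=O)[C@](O)(C=C3C=CC(=O)C(OC)=C3)[C@]2(O)C(=O)O)ccc1O | intermediate (not isolated)
14 | (1S,2R,5S,6R)-1,5-dihydroxy-2,6-bis(4-hydroxy-3-methoxyphenyl)-3,7-dioxabicyclo[3.3.0]octane-4,8-dione | COc1cc([C@H]2OC(=O)[C@]3(O)[C@@H](c4ccc(O)c(OC)c4)OC(=O)[C@]23O)ccc1O | intermediate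
15 | (1S,2R,5S,6R)-2,6-bis(4-hydroxy-3-methoxyphenyl)-3,7-dioxabicyclo[3.3.0]octane-1,4,5,8-tetrol (anomers at C4, C8) | COc1cc([C@H]2OC(O)[C@]3(O)[C@@H](c4ccc(O)c(OC)c4)OC(O)[C@]23O)ccc1O | intermediate
16 | prinsepiol, (1S,2R,5S,6R)-2,6-bis(4-hydroxy-3-methoxyphenyl)-3,7-dioxabicyclo[3.3.0]octane-1,5-diol | COc1cc([C@H]2OC[C@]3(O)[C@@H](c4ccc(O)c(OC)c4)OC[C@]23O)ccc1O | target

## Step count and least certain steps

Total step count: 9. Longest linear sequence: 9 steps (1 to 16; 8 steps counted from 3).

**Step 7 (key step).** The quinone methides 11 and 13 may be consumed by channels other than the 5-exo capture. The most likely are loss of carbon dioxide from the carboxyl group on the carbon next to the methide carbon (a decarboxylative fragmentation), further oxidation of the lactone benzylic C–H bonds, and incomplete facial selectivity in the closure of ring A. The fallback separates the C–H oxidation from the ring closure; it sets out from 8 and returns at 14. Hydrogenolysis of 8 (H2, Pd/C) gives dimethyl (2S,3S)-2,3-dihydroxy-2,3-bis(4-hydroxy-3-methoxybenzyl)butanedioate F1. DDQ in methanol–dioxane then oxidises both benzylic positions with capture of the quinone methides by the solvent (benzylic methoxylation of 4-alkylphenols, with the carboxyls masked as esters so that they cannot be lost), giving dimethyl (2S,3S)-2,3-dihydroxy-2,3-bis[(4-hydroxy-3-methoxyphenyl)(methoxy)methyl]butanedioate F2; the configuration at the new carbons does not matter. TsOH in wet acetonitrile ionises the p-hydroxybenzyl ethers, and each benzylic center is captured by the neighbouring ester group with loss of methanol. This should give 14 under conditions in which C2 and C6 can settle on the hydroxyl face.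

**Step 3.** The hindered, fully substituted enolate 6 may react slowly in the SN2 step, so that ring-opening β-elimination or ester condensation takes over on warming, and attack on the wrong face would give the meso diester. The fallback sets out from 5 and returns at 10. Enolate 6 is generated as before and treated with 4-benzyloxy-3-methoxybenzaldehyde F3 (carbonyl addition is much faster than alkylation at −78 °C), then with acetic anhydride to trap the aldolate as dimethyl (4S,5S)-4-[acetoxy(4-benzyloxy-3-methoxyphenyl)methyl]-5-[(4-benzyloxy-3-methoxyphenyl)methyl]-2,2-dimethyl-1,3-dioxolane-4,5-dicarboxylate F4. Hydrogenolysis (H2, Pd/C, EtOAc–AcOH) removes the benzylic acetoxy group and both benzyl ethers to give dimethyl (4S,5S)-4,5-bis(4-hydroxy-3-methoxybenzyl)-2,2-dimethyl-1,3-dioxolane-4,5-dicarboxylate F5. Aqueous HCl in methanol converts F5 into F1, and LiOH then gives 10.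

**Step 2.** The facial selectivity of the first alkylation may be lower than expected, or opposite. The absolute configuration of 7 is decided here: the epimer of 5 at the quaternary carbon gives the enantiomer of 6 on enolisation. The relative configuration of purified 5 is therefore established before step 3. If the bromide is found to enter trans to the vicinal ester, the stereochemical design changes from retention–retention to inversion–inversion; this fallback sets out from 2 and returns at 6, from which step 3 leads to 7. The commercial enantiomeric acetonide, dimethyl (4R,5R)-2,2-dimethyl-1,3-dioxolane-4,5-dicarboxylate F6, is alkylated with 2 to give dimethyl (4S,5R)-4-[(4-benzyloxy-3-methoxyphenyl)methyl]-2,2-dimethyl-1,3-dioxolane-4,5-dicarboxylate F7. Enolisation of F7 at its remaining C–H gives the same enolate 6.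

**Step 9.** BF3·OEt2 may ionise the benzylic bonds C2–O3 and C6–O7, which are para to free phenols, leading to epimerisation at C2 and C6 or to reductive ring opening by the silane. The fallback sets out from 15 and returns at 16. Acetic anhydride in pyridine acetylates the phenolic and anomeric hydroxyls (the tertiary ones stay free) to give (1S,2R,5S,6R)-4,8-diacetoxy-2,6-bis(4-acetoxy-3-methoxyphenyl)-3,7-dioxabicyclo[3.3.0]octane-1,5-diol F8. Et3SiH with BF3·OEt2 at −40 °C reduces the anomeric acetates, while the aryl acetates, much poorer donors than phenols, suppress benzylic ionisation, giving prinsepiol 4',4''-di-O-acetate F9. K2CO3 in methanol then gives 16.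

**Step 8.** Reduction may go past the lactol, or stop short because polyaluminated intermediates precipitate. The fallback sets out from 14 and returns at 16. LiAlH4 in THF at reflux reduces both lactones fully to (1R,2S,3S,4R)-1,4-bis(4-hydroxy-3-methoxyphenyl)-2,3-bis(hydroxymethyl)butane-1,2,3,4-tetrol F10. Catalytic HCl in THF–MeCN ionises each benzylic hydroxyl para to the phenol, and the primary hydroxyl on the other carbinol carbon closes each oxolane (5-exo), with the aryl groups expected on the convex face. This gives 16 directly.

## Further compounds

F1 | step 7 | dimethyl (2S,3S)-2,3-dihydroxy-2,3-bis(4-hydroxy-3-methoxybenzyl)butanedioate | COC(=O)[C@](O)(Cc1ccc(O)c(OC)c1)[C@@](O)(Cc1ccc(O)c(OC)c1)C(=O)OC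
F2 | step 7 | dimethyl (2S,3S)-2,3-dihydroxy-2,3-bis[(4-hydroxy-3-methoxyphenyl)(methoxy)methyl]butanedioate (epimers at the benzylic carbons) | COC(=O)[C@](O)(C(OC)c1ccc(O)c(OC)c1)[C@@](O)(C(OC)c1ccc(O)c(OC)c1)C(=O)OC
F3 | step 3 | 4-benzyloxy-3-methoxybenzaldehyde (commercial, used as electrophile) | COc1cc(C=O)ccc1OCc1ccccc1
F4 | step 3 | dimethyl (4S,5S)-4-[acetoxy(4-benzyloxy-3-methoxyphenyl)methyl]-5-[(4-benzyloxy-3-methoxyphenyl)methyl]-2,2-dimethyl-1,3-dioxolane-4,5-dicarboxylate (epimers at the acetoxy carbon) | COC(=O)[C@@]1(Cc2ccc(OCc3ccccc3)c(OC)c2)OC(C)(C)O[C@]1(C(OC(C)=O)c2ccc(OCc3ccccc3)c(OC)c2)C(=O)OC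
F5 | step 3 | dimethyl (4S,5S)-4,5-bis(4-hydroxy-3-methoxybenzyl)-2,2-dimethyl-1,3-dioxolane-4,5-dicarboxylate | COC(=O)[C@@]1(Cc2ccc(O)c(OC)c2)OC(C)(C)O[C@]1(Cc2ccc(O)c(OC)c2)C(=O)OC
F6 | step 2 | dimethyl (4R,5R)-2,2-dimethyl-1,3-dioxolane-4,5-dicarboxylate (commercial, used as starting material) | COC(=O)[C@@H]1OC(C)(C)O[C@H]1C(=O)OC
F7 | step 2 | dimethyl (4S,5R)-4-[(4-benzyloxy-3-methoxyphenyl)methyl]-2,2-dimethyl-1,3-dioxolane-4,5-dicarboxylate | COC(=O)[C@@]1(Cc2ccc(OCc3ccccc3)c(OC)c2)OC(C)(C)O[C@H]1C(=O)OC
F8 | step 9 | (1S,2R,5S,6R)-4,8-diacetoxy-2,6-bis(4-acetoxy-3-methoxyphenyl)-3,7-dioxabicyclo[3.3.0]octane-1,5-diol (anomers at C4, C8) | COc1cc([C@H]2OC(OC(C)=O)[C@]3(O)[C@@H](c4ccc(OC(C)=O)c(OC)c4)OC(OC(C)=O)[C@]23O)ccc1OC(C)=O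
F9 | step 9 | prinsepiol 4',4''-di-O-acetate | COc1cc([C@H]2OC[C@]3(O)[C@@H](c4ccc(OC(C)=O)c(OC)c4)OC[C@]23O)ccc1OC(C)=O
F10 | step 8 | (1R,2S,3S,4R)-1,4-bis(4-hydroxy-3-methoxyphenyl)-2,3-bis(hydroxymethyl)butane-1,2,3,4-tetrol | COc1cc([C@@H](O)[C@@](O)(CO)[C@](O)(CO)[C@H](O)c2ccc(O)c(OC)c2)ccc1O
A1 | alternative 1 | (4R,5R)-4,5-bis[4-(tert-butyldimethylsilyloxy)-3-methoxybenzoyl]-2,2-dimethyl-1,3-dioxolane | O=C(c1ccc(O[Si](C)(C)C(C)(C)C)c(OC)c1)[C@@H]2OC(C)(C)O[C@H]2C(=O)c3ccc(O[Si](C)(C)C(C)(C)C)c(OC)c3
A2 | alternative 1 | (4R,5R)-4,5-bis(benzyloxymethyl)-4,5-bis[4-(tert-butyldimethylsilyloxy)-3-methoxybenzoyl]-2,2-dimethyl-1,3-dioxolane | O=C(c1ccc(O[Si](C)(C)C(C)(C)C)c(OC)c1)[C@]2(COCc3ccccc3)OC(C)(C)O[C@@]2(COCc4ccccc4)C(=O)c5ccc(O[Si](C)(C)C(C)(C)C)c(OC)c5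
A3 | alternative 1 | benzyl chloromethyl ether | ClCOCc1ccccc1
A4 | alternative 2 | (4S,5R)-4-hydroxy-5-[4-(tert-butyldimethylsilyloxy)-3-methoxyphenyl]-4-{[4-(tert-butyldimethylsilyloxy)-3-methoxybenzyl]oxymethyl}oxolan-3-one | COc1cc([C@H]2OCC(=O)[C@]2(O)COCc3ccc(O[Si](C)(C)C(C)(C)C)c(OC)c3)ccc1O[Si](C)(C)C(C)(C)C
A5 | alternative 2 | prinsepiol bis(tert-butyldimethylsilyl) ether | COc1cc([C@H]2OC[C@]3(O)[C@@H](c4ccc(O[Si](C)(C)C(C)(C)C)c(OC)c4)OC[C@]23O)ccc1O[Si](C)(C)C(C)(C)C
A6 | alternative 3 | ferulic acid | COc1cc(/C=C/C(=O)O)ccc1O
A7 | alternative 3 | 2,6-bis(4-hydroxy-3-methoxyphenyl)-3,7-dioxabicyclo[3.3.0]octane-4,8-dione (formed as the racemate; target-series enantiomer drawn) | COc1cc([C@H]2OC(=O)[C@@H]3[C@@H](c4ccc(O)c(OC)c4)OC(=O)[C@H]23)ccc1O
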